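The data were generated by integration for an exercise; the scatter is artificial.

Time is what I want out of the reckoning, so I ask how the lost starting material divides, not how fast it goes.

| flask | starting material | second substrate | precatalyst | remark | time |
|---|---|---|---|---|---|
| beta | 30 mM | 40 mM | 4.2 µM | run made earlier |  |
| gamma | 10 mM | 40 mM | 4.2 µM | run made earlier |  |
| ochre | 20 mM | 40.0 mM | 4.2 µM |  | 10 min |
| red | 20 mM | 40.0 mM | 10 µM |  | 10 min |

| run | time / s | target / % | starting material / % |
|---|---|---|---|
| beta | 15.0 | 2.0 | 94.1 |
| beta | 30.0 | 0.3 | 89.0 |
| beta | 50.0 | 4.3 | 82.2 |
| beta | 60.0 | 6.6 | 79.0 |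
| beta | 80.0 | 5.5 | 70.8 |
| beta | 90.0 | 5.9 | 68.7 |
| beta | 120 | 9.8 | 62.1 |
| gamma | 10.0 | 0 | 96.3 |
| gamma | 20.0 | 1.0 | 92.4 |
| gamma | 30.0 | 1.2 | 89.2 |
| gamma | 50.0 | 5.2 | 82.2 |
| gamma | 80.0 | 9.3 | 70.8 |
| gamma | 90.0 | 9.5 | 68.0 |
| gamma | 120 | 11.7 | 57.8 |

(scatter of a reading: 1 percentage point)

* which of the two there is more of at the end, ochre (target / uncatalysed product)
* which of the two there is more of at the end, red (target / uncatalysed product)
* how much target is there at the end, in percent of the starting material charged: ochre
* how much target is there at the end, in percent of the starting material charged: red

- the numbers in the tables scatter by 1 percentage point (one standard deviation)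
- a reading or a percentage of target counts all its forms, free or not
- no earlier run changes the charge of precatalyst; that part of a forecast is a guess
- a reading of starting material is of its free form alone

Examiner: What do the earlier runs show about the loss?

Candidate: At 120 s, beta keeps 62.1% of its charge and gamma 57.8%, although their charges differ by a factor of 3.00. So the loss looks first order in starting material, and the two readings give a mean constant of 0.00426 s⁻¹.

Examiner: And where does the lost material go?

Candidate: I count whatever is lost and isn't target as uncatalysed product. Pooled at 30.0 s, the two runs keep 89.1% and hold 0.750% target, which is 0.0739 target per uncatalysed product, so target lags. From 30.0 s to 120 s the pooled gains give 0.522. This is the late split, target formed per uncatalysed product formed after the lag, a selectivity factor. Dividing one gain by the other takes time out of the reckoning, but carrying it past 120 s unchanged is my assumption. Beta alone gives 0.546 and gamma alone 0.502, so I take it as independent of the starting charge.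

Examiner: Ochre, then?

Candidate: Ochre has the same precatalyst and second substrate, so I give it the same lag and late split. The constant leaves a fraction 7.74% at the end, and what is lost after 30.0 s divides by the split, which with the target of the lag gives 28.7% target.

Examiner: Red has more precatalyst, and no run varies that. What now?

Candidate: That is a guess. I take the target path as first order in catalyst and the uncatalysed path as indifferent to it, so red's late split becomes 1.24. That is above one. The faster total loss leaves 2.30%, and with ochre's lag kept that gives 48.9% target beside 48.8% uncatalysed product, a near tie.

The forecast gave 23% and 43%, below my figures, with uncatalysed product ahead in ochre and uncatalysed product in red, calling red “close, slightly favouring uncatalysed product”.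

Ochre ends at 31.8% target, and the larger of the two there is uncatalysed product. Red ends at 55.6% target, and the larger of the two there is target.

    starting material + enzyme ⇌ complex A (K = 110 M⁻¹, k = 90000 M⁻¹ s⁻¹)
    complex A → enzyme + target (k = 18.0 s⁻¹)
    precatalyst ⇌ enzyme (K = 1.70, k = 0.0800 s⁻¹)
    starting material → uncatalysed product (k = 0.00270 s⁻¹)
    second substrate + enzyme ⇌ complex B (K = 76.0 M⁻¹, k = 10000 M⁻¹ s⁻¹)
    starting material + target ⇌ idle adduct, settled at all times (K = 25.0 M⁻¹)
    complex B → enzyme + second product (k = 6.60 s⁻¹)

Counted over the whole run, the flasks end with 0.538 target per uncatalysed product in ochre and 1.32 in red. The gap between the two flasks comes from the difference in precatalyst charge: with that difference taken away, red gives 31.8% target, not 55.6%.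

For a neighbour of red charged with 50 mM of starting material, my late split 1.24, the same lag and 3.4% left give 48.2% target. The computed flask holds 48.5% target beside 46.1% uncatalysed product.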